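**Strategy.** Everything rests on reading the bond shared by the oxirane and the six-membered ring (C1–C6 of the 7-oxabicyclo[4.1.0]heptan-2-one core, α,β to the C2 ketone) as the C=C of a 2-methylcyclohex-2-enone. The carbocycle is therefore closed at this bond by ring-closing metathesis of an acyclic isopropenyl ketone, whose two contiguous stereocentres (C3–O and the C4 branch) come from a trans-selective cuprate addition to a chiral butenolide. Alkaline hydrogen peroxide then adds the oxirane oxygen anti to both ring substituents. The side chain grows from an α-methylene aldehyde by asymmetric allylation and cross-metathesis, followed by the two esterifications.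

Key step: step 9

Remark on numbering: ring atoms of the bicyclic compounds are numbered as in the target name (C1 methyl-bearing oxirane carbon, C2 ketone, C3 O-bearing carbon, C4 branch carbon, C5 CH2, C6 oxirane CH).

Step 1
Reactants: 1 (S)-5-(hydroxymethyl)furan-2(5H)-one
Product: 2 (S)-5-[(triethylsilyloxy)methyl]furan-2(5H)-one
Conditions: Et3SiCl, imidazole, CH2Cl2, 0 °C
Reagents that add atoms: chlorotriethylsilane, CC[Si](Cl)(CC)CC
Why: Imidazole-mediated O-silylation of the primary alcohol; the stereocentre is not touched.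

Step 2
Reactants: 2 (S)-5-[(triethylsilyloxy)methyl]furan-2(5H)-one; 3 2-bromo-3,3-diethoxyprop-1-ene
Product: 6 (4R,5S)-4-(3,3-diethoxyprop-1-en-2-yl)-5-[(triethylsilyloxy)methyl]dihydrofuran-2(3H)-one, via (3,3-diethoxyprop-1-en-2-yl)lithium 4 (not isolated), via lithium bis(3,3-diethoxyprop-1-en-2-yl)cuprate 5 (not isolated)
Conditions: 3, t-BuLi, Et2O, −78 °C; CuBr·SMe2, −78 to −40 °C; then 2, −78 °C; aq NH4Cl
Reagents that add atoms: none
Why: Conjugate addition of a Gilman vinylcuprate to the butenolide; the reagent should enter anti to the C5 silyloxymethyl group, setting C4 trans to C5 by ring control.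

Step 3
Reactants: 6 (4R,5S)-4-(3,3-diethoxyprop-1-en-2-yl)-5-[(triethylsilyloxy)methyl]dihydrofuran-2(3H)-one
Product: 7 (2S,3R)-3-(3,3-diethoxyprop-1-en-2-yl)-5-oxotetrahydrofuran-2-carbaldehyde
Conditions: (COCl)2, DMSO, CH2Cl2, −78 to −30 °C; then Et3N, −78 to 0 °C
Reagents that add atoms: none
Why: Swern oxidation applied directly to the primary triethylsilyl ether, which the chlorosulfonium salt cleaves in the flask; the α-centre is already the more stable trans isomer, so it should not erode.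

Step 4
Reactants: 7 (2S,3R)-3-(3,3-diethoxyprop-1-en-2-yl)-5-oxotetrahydrofuran-2-carbaldehyde; 8 isopropenylmagnesium bromide
Product: 9 (4R,5S)-4-(3,3-diethoxyprop-1-en-2-yl)-5-(1-hydroxy-2-methylprop-2-en-1-yl)dihydrofuran-2(3H)-one (both carbinol epimers)
Conditions: THF, −78 °C; aq NH4Cl
Reagents that add atoms: none
Why: Grignard 1,2-addition, much faster at the aldehyde than at the lactone at −78 °C; the new carbinol centre forms as a mixture, which does not matter because it is oxidised in step 7.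

Step 5
Reactants: 9 (4R,5S)-4-(3,3-diethoxyprop-1-en-2-yl)-5-(1-hydroxy-2-methylprop-2-en-1-yl)dihydrofuran-2(3H)-one
Product: 10 (4R,5S)-4-(3,3-diethoxyprop-1-en-2-yl)-5-(1-hydroxy-2-methylprop-2-en-1-yl)tetrahydrofuran-2-ol (lactol, anomers)
Conditions: i-Bu2AlH (2.3 equiv), CH2Cl2, −78 °C; Rochelle salt
Reagents that add atoms: none
Why: Partial reduction of the γ-lactone with i-Bu2AlH stops at the lactol because the tetrahedral aluminate is stable at −78 °C; the anomeric centre is removed in step 6.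

Step 6
Reactants: 10 (4R,5S)-4-(3,3-diethoxyprop-1-en-2-yl)-5-(1-hydroxy-2-methylprop-2-en-1-yl)tetrahydrofuran-2-ol
Product: 11 (4S,5R)-5-(3,3-diethoxyprop-1-en-2-yl)-2-methylocta-1,7-diene-3,4-diol (C3 epimers)
Conditions: Ph3PCH3Br, KN(SiMe3)2, THF, 0 °C to rt
Reagents that add atoms: methylenetriphenylphosphorane, C=P(c1ccccc1)(c1ccccc1)c1ccccc1
Why: Wittig methylenation of the open hydroxy-aldehyde form of the lactol; it gives the terminal vinyl group and frees the C4 hydroxyl without touching C4 or C5.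

Step 7
Reactants: 11 (4S,5R)-5-(3,3-diethoxyprop-1-en-2-yl)-2-methylocta-1,7-diene-3,4-diol
Product: 12 (4S,5R)-5-(3,3-diethoxyprop-1-en-2-yl)-4-hydroxy-2-methylocta-1,7-dien-3-one
Conditions: MnO2 (activated, excess), CH2Cl2, rt
Reagents that add atoms: none
Why: Chemoselective MnO2 oxidation of the allylic carbinol; the saturated secondary alcohol should stay untouched, and both C3 epimers converge on one ketone.

Step 8
Reactants: 12 (4S,5R)-5-(3,3-diethoxyprop-1-en-2-yl)-4-hydroxy-2-methylocta-1,7-dien-3-one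
Product: 13 (4S,5R)-4-[(tert-butyldimethylsilyl)oxy]-5-(3,3-diethoxyprop-1-en-2-yl)-2-methylocta-1,7-dien-3-one
Conditions: t-BuMe2SiOTf, 2,6-lutidine, CH2Cl2, −78 °C
Reagents that add atoms: tert-butyldimethylsilyl trifluoromethanesulfonate, CC(C)(C)[Si](C)(C)OS(=O)(=O)C(F)(F)F
Why: O-silylation of the hindered α-hydroxy ketone with a silyl triflate; it masks the hydroxyl against the base of step 10.

Step 9
Reactants: 13 (4S,5R)-4-[(tert-butyldimethylsilyl)oxy]-5-(3,3-diethoxyprop-1-en-2-yl)-2-methylocta-1,7-dien-3-one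
Product: 14 (5R,6S)-6-[(tert-butyldimethylsilyl)oxy]-5-(3,3-diethoxyprop-1-en-2-yl)-2-methylcyclohex-2-en-1-one
Conditions: second-generation Grubbs catalyst RuCl2(=CHPh)(PCy3)(H2IMes) (5 mol %), CH2Cl2 (0.005 M), 40 °C
Reagents that add atoms: none
Why: Ring-closing olefin metathesis: the ruthenium benzylidene initiates at the monosubstituted C7=C8 alkene of 13, and the resulting alkylidene adds across the 1,1-disubstituted C1=C2 alkene of the isopropenyl ketone through a ruthenacyclobutane whose cycloreversion forms the ring C=C and expels ethylene. The closest known reaction type is the metathesis closure of isopropenyl ketone dienes to 2-methylcyclohex-2-enones. The one ring closed is the six-membered carbocycle, by joining C2 and C7 of 13, the two carbons that become the oxirane carbons C1 and C6 of the target. No stereocentre is formed, and C4 and C5 of 13 pass through unchanged because the conditions are neutral. The selectivity needed is chemoselectivity against the third, acetal-bearing 1,1-disubstituted alkene, secured because its engagement would give a cyclobutene or a tetrasubstituted cyclopentene. High dilution should suppress intermolecular cross-metathesis.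

Step 10
Reactants: 14 (5R,6S)-6-[(tert-butyldimethylsilyl)oxy]-5-(3,3-diethoxyprop-1-en-2-yl)-2-methylcyclohex-2-en-1-one
Product: 15 (1S,3S,4R,6S)-3-[(tert-butyldimethylsilyl)oxy]-4-(3,3-diethoxyprop-1-en-2-yl)-1-methyl-7-oxabicyclo[4.1.0]heptan-2-one
Conditions: 30% H2O2, LiOH (0.2 equiv), MeOH, 0 °C
Reagents that add atoms: hydrogen peroxide, OO
Why: Weitz–Scheffer nucleophilic epoxidation; hydroperoxide should add axially to the enone β-carbon on the face anti to the pseudo-equatorial C5 branch and the pseudo-axial C6 silyloxy group (as with carvone), setting both oxirane centres, while the pseudo-equatorial C6–H is poorly aligned for enolisation.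

Step 11
Reactants: 15 (1S,3S,4R,6S)-3-[(tert-butyldimethylsilyl)oxy]-4-(3,3-diethoxyprop-1-en-2-yl)-1-methyl-7-oxabicyclo[4.1.0]heptan-2-one
Product: 16 2-[(1S,3S,4R,6S)-3-[(tert-butyldimethylsilyl)oxy]-1-methyl-2-oxo-7-oxabicyclo[4.1.0]heptan-4-yl]prop-2-enal
Conditions: pyridinium p-toluenesulfonate, acetone/H2O, rt
Reagents that add atoms: water, O
Why: Mild acid-catalysed acetal hydrolysis releases the α-methylene aldehyde; the silyl ether and the epoxy ketone should tolerate the weak acid.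

Step 12
Reactants: 16 2-[(1S,3S,4R,6S)-3-[(tert-butyldimethylsilyl)oxy]-1-methyl-2-oxo-7-oxabicyclo[4.1.0]heptan-4-yl]prop-2-enal; 17 allyltributylstannane
Product: 18 (1S,3S,4R,6S)-3-[(tert-butyldimethylsilyl)oxy]-4-[(3S)-3-hydroxyhexa-1,5-dien-2-yl]-1-methyl-7-oxabicyclo[4.1.0]heptan-2-one
Conditions: (S)-BINOL (20 mol %), Ti(OiPr)4 (10 mol %), 4 Å MS, CH2Cl2, −20 °C
Reagents that add atoms: none
Why: Keck asymmetric allylation; the (S)-BINOL–titanium catalyst should direct the allylstannane to the Si face of the aldehyde (catalyst control), giving the (S)-carbinol, while the hindered ring ketone does not react.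

Step 13
Reactants: 18 (1S,3S,4R,6S)-3-[(tert-butyldimethylsilyl)oxy]-4-[(3S)-3-hydroxyhexa-1,5-dien-2-yl]-1-methyl-7-oxabicyclo[4.1.0]heptan-2-one; 19 2-methylbut-2-ene
Product: 20 (1S,3S,4R,6S)-3-[(tert-butyldimethylsilyl)oxy]-4-[(3S)-3-hydroxy-6-methylhepta-1,5-dien-2-yl]-1-methyl-7-oxabicyclo[4.1.0]heptan-2-one
Conditions: second-generation Grubbs catalyst RuCl2(=CHPh)(PCy3)(H2IMes) (5 mol %), 19 (excess), CH2Cl2, 40 °C
Reagents that add atoms: none
Why: Olefin cross-metathesis of the monosubstituted alkene with excess 2-methylbut-2-ene turns the allyl into a prenyl group; it is run before acylation so that ring closure onto an unsaturated ester cannot compete.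

Step 14
Reactants: 20 (1S,3S,4R,6S)-3-[(tert-butyldimethylsilyl)oxy]-4-[(3S)-3-hydroxy-6-methylhepta-1,5-dien-2-yl]-1-methyl-7-oxabicyclo[4.1.0]heptan-2-one; 21 3-methylbut-2-enoic acid
Product: 22 (3S)-2-[(1S,3S,4R,6S)-3-[(tert-butyldimethylsilyl)oxy]-1-methyl-2-oxo-7-oxabicyclo[4.1.0]heptan-4-yl]-6-methylhepta-1,5-dien-3-yl 3-methylbut-2-enoate
Conditions: dicyclohexylcarbodiimide, 4-(dimethylamino)pyridine (cat.), CH2Cl2, 0 °C to rt
Reagents that add atoms: none
Why: Steglich esterification of the secondary allylic alcohol; the C–O bond of the carbinol is not broken, so its configuration is retained.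

Step 15
Reactants: 22 (3S)-2-[(1S,3S,4R,6S)-3-[(tert-butyldimethylsilyl)oxy]-1-methyl-2-oxo-7-oxabicyclo[4.1.0]heptan-4-yl]-6-methylhepta-1,5-dien-3-yl 3-methylbut-2-enoate
Product: 23 (3S)-2-[(1S,3S,4R,6S)-3-hydroxy-1-methyl-2-oxo-7-oxabicyclo[4.1.0]heptan-4-yl]-6-methylhepta-1,5-dien-3-yl 3-methylbut-2-enoate
Conditions: HF·pyridine, pyridine, THF, 0 °C
Reagents that add atoms: none
Why: Fluoride-mediated desilylation under buffered, weakly acidic conditions that should spare the ester, the oxirane and the centre α to the ketone.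

Step 16
Reactants: 23 (3S)-2-[(1S,3S,4R,6S)-3-hydroxy-1-methyl-2-oxo-7-oxabicyclo[4.1.0]heptan-4-yl]-6-methylhepta-1,5-dien-3-yl 3-methylbut-2-enoate; 24 angelic acid, (Z)-2-methylbut-2-enoic acid
Product: 26 (1S,3S,4R,6S)-1-methyl-4-{(3S)-6-methyl-3-[(3-methylbut-2-enoyl)oxy]hepta-1,5-dien-2-yl}-2-oxo-7-oxabicyclo[4.1.0]heptan-3-yl (2Z)-2-methylbut-2-enoate, via (Z)-2-methylbut-2-enoic 2,4,6-trichlorobenzoic anhydride 25 (not isolated)
Conditions: 24, 2,4,6-Cl3C6H2COCl, Et3N, toluene, rt; then 23, 70 °C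
Reagents that add atoms: none
Why: Yamaguchi-type esterification through the preformed mixed anhydride without a nucleophilic catalyst, the established way to acylate with angelic acid without Z to E isomerisation; the carbinol configuration is retained.

**Compound list**

1 | (S)-5-(hydroxymethyl)furan-2(5H)-one | O=C1C=C[C@@H](CO)O1 | starting material
2 | (S)-5-[(triethylsilyloxy)methyl]furan-2(5H)-one | O=C1C=C[C@@H](CO[Si](CC)(CC)CC)O1 | intermediate
3 | 2-bromo-3,3-diethoxyprop-1-ene | C=C(Br)C(OCC)OCC | starting material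
4 | (3,3-diethoxyprop-1-en-2-yl)lithium | [Li]C(=C)C(OCC)OCC | intermediate
5 | lithium bis(3,3-diethoxyprop-1-en-2-yl)cuprate | [Li+].C=C([Cu-]C(=C)C(OCC)OCC)C(OCC)OCC | intermediate
6 | (4R,5S)-4-(3,3-diethoxyprop-1-en-2-yl)-5-[(triethylsilyloxy)methyl]dihydrofuran-2(3H)-one | O=C1C[C@H](C(=C)C(OCC)OCC)[C@@H](CO[Si](CC)(CC)CC)O1 | intermediate
7 | (2S,3R)-3-(3,3-diethoxyprop-1-en-2-yl)-5-oxotetrahydrofuran-2-carbaldehyde | O=C1C[C@H](C(=C)C(OCC)OCC)[C@@H](C=O)O1 | intermediate
8 | isopropenylmagnesium bromide | C=C(C)[Mg]Br | starting material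
9 | (4R,5S)-4-(3,3-diethoxyprop-1-en-2-yl)-5-(1-hydroxy-2-methylprop-2-en-1-yl)dihydrofuran-2(3H)-one (carbinol epimers) | O=C1C[C@H](C(=C)C(OCC)OCC)[C@@H](C(O)C(C)=C)O1 | intermediate
10 | (4R,5S)-4-(3,3-diethoxyprop-1-en-2-yl)-5-(1-hydroxy-2-methylprop-2-en-1-yl)tetrahydrofuran-2-ol (anomers) | OC1C[C@H](C(=C)C(OCC)OCC)[C@@H](C(O)C(C)=C)O1 | intermediate
11 | (4S,5R)-5-(3,3-diethoxyprop-1-en-2-yl)-2-methylocta-1,7-diene-3,4-diol (C3 epimers) | C=CC[C@H](C(=C)C(OCC)OCC)[C@H](O)C(O)C(C)=C | intermediate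
12 | (4S,5R)-5-(3,3-diethoxyprop-1-en-2-yl)-4-hydroxy-2-methylocta-1,7-dien-3-one | C=CC[C@H](C(=C)C(OCC)OCC)[C@H](O)C(=O)C(C)=C | intermediate
13 | (4S,5R)-4-[(tert-butyldimethylsilyl)oxy]-5-(3,3-diethoxyprop-1-en-2-yl)-2-methylocta-1,7-dien-3-one | C=CC[C@H](C(=C)C(OCC)OCC)[C@H](O[Si](C)(C)C(C)(C)C)C(=O)C(C)=C | intermediate
14 | (5R,6S)-6-[(tert-butyldimethylsilyl)oxy]-5-(3,3-diethoxyprop-1-en-2-yl)-2-methylcyclohex-2-en-1-one | C=C(C(OCC)OCC)[C@H]1CC=C(C)C(=O)[C@H]1O[Si](C)(C)C(C)(C)C | intermediate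
15 | (1S,3S,4R,6S)-3-[(tert-butyldimethylsilyl)oxy]-4-(3,3-diethoxyprop-1-en-2-yl)-1-methyl-7-oxabicyclo[4.1.0]heptan-2-one | C=C(C(OCC)OCC)[C@H]1C[C@@H]2O[C@]2(C)C(=O)[C@H]1O[Si](C)(C)C(C)(C)C | intermediate
16 | 2-[(1S,3S,4R,6S)-3-[(tert-butyldimethylsilyl)oxy]-1-methyl-2-oxo-7-oxabicyclo[4.1.0]heptan-4-yl]prop-2-enal | C=C(C=O)[C@H]1C[C@@H]2O[C@]2(C)C(=O)[C@H]1O[Si](C)(C)C(C)(C)C | intermediate
17 | allyltributylstannane | C=CC[Sn](CCCC)(CCCC)CCCC | starting material
18 | (1S,3S,4R,6S)-3-[(tert-butyldimethylsilyl)oxy]-4-[(3S)-3-hydroxyhexa-1,5-dien-2-yl]-1-methyl-7-oxabicyclo[4.1.0]heptan-2-one | C=C([C@H](CC=C)O)[C@H]1C[C@@H]2O[C@]2(C)C(=O)[C@H]1O[Si](C)(C)C(C)(C)C | intermediate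
19 | 2-methylbut-2-ene | CC=C(C)C | starting material
20 | (1S,3S,4R,6S)-3-[(tert-butyldimethylsilyl)oxy]-4-[(3S)-3-hydroxy-6-methylhepta-1,5-dien-2-yl]-1-methyl-7-oxabicyclo[4.1.0]heptan-2-one | C=C([C@H](CC=C(C)C)O)[C@H]1C[C@@H]2O[C@]2(C)C(=O)[C@H]1O[Si](C)(C)C(C)(C)C | intermediate
21 | 3-methylbut-2-enoic acid | CC(C)=CC(=O)O | starting material
22 | (3S)-2-[(1S,3S,4R,6S)-3-[(tert-butyldimethylsilyl)oxy]-1-methyl-2-oxo-7-oxabicyclo[4.1.0]heptan-4-yl]-6-methylhepta-1,5-dien-3-yl 3-methylbut-2-enoate | C=C([C@H](CC=C(C)C)OC(=O)C=C(C)C)[C@H]1C[C@@H]2O[C@]2(C)C(=O)[C@H]1O[Si](C)(C)C(C)(C)C | intermediate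
23 | (3S)-2-[(1S,3S,4R,6S)-3-hydroxy-1-methyl-2-oxo-7-oxabicyclo[4.1.0]heptan-4-yl]-6-methylhepta-1,5-dien-3-yl 3-methylbut-2-enoate | C=C([C@H](CC=C(C)C)OC(=O)C=C(C)C)[C@H]1C[C@@H]2O[C@]2(C)C(=O)[C@H]1O | intermediate
24 | angelic acid, (Z)-2-methylbut-2-enoic acid | C/C=C(/C)C(=O)O | starting material
25 | (Z)-2-methylbut-2-enoic 2,4,6-trichlorobenzoic anhydride | C/C=C(/C)C(=O)OC(=O)c1c(Cl)cc(Cl)cc1Cl | intermediate
26 | (1S,3S,4R,6S)-1-methyl-4-{(3S)-6-methyl-3-[(3-methylbut-2-enoyl)oxy]hepta-1,5-dien-2-yl}-2-oxo-7-oxabicyclo[4.1.0]heptan-3-yl (2Z)-2-methylbut-2-enoate | C=C([C@H](CC=C(C)C)OC(=O)C=C(C)C)[C@H]1C[C@@H]2O[C@]2(C)C(=O)[C@H]1OC(=O)/C(C)=C\C | target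

**Total step count:** 16. **Longest linear sequence:** 16 steps (1 to 26).

**Steps most likely to fail**

1. Step 16. The activated angeloyl unit may isomerise from Z to E, or acylation of the hindered α-hydroxy ketone may be slow enough for base to epimerise the centre next to the ketone. Fallback: setting out from 23, Steglich coupling with 2-[bis(2,2,2-trifluoroethoxy)phosphoryl]propanoic acid would give the phosphonopropionate ester F1. Deprotonation with KN(SiMe3)2/18-crown-6 at −78 °C and Still–Gennari olefination with acetaldehyde would then build the Z-configured 2-methylbut-2-enoate in place and return to 26.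

2. Step 3. Cleavage of the silyl ether by the chlorosulfonium salt may be incomplete, or the sensitive α-acyloxy aldehyde may degrade during the long activation period. Fallback: setting out from 6, HF·pyridine buffered with pyridine in THF would remove the triethylsilyl group to give (4R,5S)-4-(3,3-diethoxyprop-1-en-2-yl)-5-(hydroxymethyl)dihydrofuran-2(3H)-one F2, and a separate Dess–Martin oxidation would return to 7.

3. Step 12. Catalyst turnover may be poor, or facial control insufficient, at the hindered α-branched enal. Fallback: setting out from 16, stoichiometric B-allyldiisopinocampheylborane of the (+)-α-pinene series (made from (−)-B-methoxydiisopinocampheylborane and allylmagnesium bromide) in Et2O at −78 °C, with NaBO3 work-up, would give 18 directly. This Brown allylboration goes through a closed boron-chair transition state under reagent control without a Lewis acid, and it makes no new compound (F0).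

Further compounds
F1 | step 16 | (3S)-2-[(1S,3S,4R,6S)-3-({2-[bis(2,2,2-trifluoroethoxy)phosphoryl]propanoyl}oxy)-1-methyl-2-oxo-7-oxabicyclo[4.1.0]heptan-4-yl]-6-methylhepta-1,5-dien-3-yl 3-methylbut-2-enoate | C=C([C@H](CC=C(C)C)OC(=O)C=C(C)C)[C@H]1C[C@@H]2O[C@]2(C)C(=O)[C@H]1OC(=O)C(C)P(=O)(OCC(F)(F)F)OCC(F)(F)F
F2 | step 3 | (4R,5S)-4-(3,3-diethoxyprop-1-en-2-yl)-5-(hydroxymethyl)dihydrofuran-2(3H)-one | O=C1C[C@H](C(=C)C(OCC)OCC)[C@@H](CO)O1
F0 | step 12 | none | none
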